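## Retrosynthetic overview
1. Target 21 comes from diol acetate 20 and its bis-silyl ether 19. The ring ketone and the acid are carried as a secondary and a primary silyl ether and are oxidised together in the last step.
2. The key disconnection is the bond from quaternary C4 to the side chain. It joins C10 enone 9 (fragment 1) and the C8 organocerium reagent 17 made from iodide 15 (fragment 2). Attack anti to the C5 pentenyl group sets C4, and the alkoxide is trapped in the flask as the acetate.
3. Enone 9 comes from lipase resolution of (±)-trans-hydroxy enone 7. Compound 7 comes from Piancatelli rearrangement of furylcarbinol 5, made from furan 3 and (Z)-hex-3-enal 2. Leaf alcohol 1 supplies the Z-alkene.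
4. Iodide 15 comes from cyclooctene 10 by ozonolysis/NaBH4, monobromination, silylation and Finkelstein exchange.
5. There is only one carbocycle. It is formed in step 3 (furan to cyclopentenone), before the coupling.

Assumption: the lipase follows Kazlauskas' rule with the branched C5 side as the large group, so (4R,5S)-7 is acetylated and (4S,5R)-8 is left; the sense is confirmed on 8 by Mosher ester analysis before going on.

## Route

**Step 1**
Reactants: 1 (Z)-hex-3-en-1-ol
Product: 2 (Z)-hex-3-enal
Conditions: IBX (1.3 equiv), DMSO, rt, 2 h; H2O, pentane extraction; used at once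
Reagents that add atoms: none
Why: IBX oxidation of a primary alcohol stops at the aldehyde and uses neither base nor strong acid, so the skipped Z-alkene neither moves into conjugation nor isomerises.

**Step 2**
Reactants: 3 furan; 2 (Z)-hex-3-enal
Product: 5 (±)-(Z)-1-(furan-2-yl)hex-3-en-1-ol, via 2-furyllithium 4 (not isolated)
Conditions: 3 (1.3 equiv), n-BuLi (1.1 equiv), THF, −78 → 0 °C, 1 h; then 2, −78 °C, 30 min; sat. aq NH4Cl
Reagents that add atoms: none
Why: Heteroatom-directed α-lithiation of furan followed by 1,2-addition of the organolithium to the aldehyde is faster at −78 °C than deprotonation of the activated CH2, and the racemic carbinol centre does not matter because it is planarised in step 3.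

**Step 3**
Reactants: 5 (±)-(Z)-1-(furan-2-yl)hex-3-en-1-ol
Product: 7 (±)-trans-4-hydroxy-5-[(Z)-pent-2-en-1-yl]cyclopent-2-en-1-one, via hydroxypentadienyl cation 6 (not isolated)
Conditions: Dy(OTf)3 (10 mol %), t-BuOH–H2O (5:1), 80 °C, 6–12 h
Reagents that add atoms: water `O`
Why: In this Piancatelli rearrangement the Lewis acid ionises the carbinol, water adds at furan C5, the ring opens to cation 6, and its conrotatory 4π electrocyclisation from the out,out geometry gives only the trans-4,5-disubstituted enone, here as the racemate.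

**Step 4**
Reactants: 7 (±)-trans-4-hydroxy-5-[(Z)-pent-2-en-1-yl]cyclopent-2-en-1-one
Product: 8 (4S,5R)-4-hydroxy-5-[(Z)-pent-2-en-1-yl]cyclopent-2-en-1-one
Conditions: Burkholderia cepacia lipase (Amano PS, immobilised), vinyl acetate (3 equiv), MTBE, 30 °C, to 52–55% conversion; chromatography
Reagents that add atoms: none
Why: In this lipase-catalysed kinetic resolution by irreversible transesterification the (4R,5S)-enantiomer is acetylated (Kazlauskas' rule), so just past half conversion the unreacted (4S,5R)-alcohol remains in ≥98% ee, which fixes the absolute configuration of the pentenyl-bearing carbon.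

**Step 5**
Reactants: 8 (4S,5R)-4-hydroxy-5-[(Z)-pent-2-en-1-yl]cyclopent-2-en-1-one
Product: 9 (4S,5R)-4-[(tert-butyldimethylsilyl)oxy]-5-[(Z)-pent-2-en-1-yl]cyclopent-2-en-1-one
Conditions: TBSCl (1.2 equiv), imidazole (2 equiv), CH2Cl2, 0 °C → rt
Reagents that add atoms: tert-butyldimethylsilyl chloride `CC(C)(C)[Si](C)(C)Cl`
Why: Imidazole-promoted silylation of the secondary alcohol removes the acidic OH before the organometallic step under conditions too mild to epimerise C5 or shift the enone, and no stereocentre is touched.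

**Step 6**
Reactants: 10 (Z)-cyclooctene
Product: 12 octane-1,8-diol, via 8-hydroperoxy-8-methoxyoctanal 11 (not isolated)
Conditions: O3, CH2Cl2–MeOH (1:1), −78 °C; then NaBH4 (3 equiv), −78 °C → rt
Reagents that add atoms: ozone `[O-][O+]=O`
Why: Ozonolysis in methanol with reductive NaBH4 work-up cuts the only double bond of the symmetrical ring and gives the linear C8 chain with both ends at the alcohol level.

**Step 7**
Reactants: 12 octane-1,8-diol
Product: 13 8-bromooctan-1-ol
Conditions: 48% aq HBr (1.2 equiv), toluene, reflux, 24 h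
Reagents that add atoms: hydrogen bromide `Br`
Why: In this two-phase SN2 monobromination of a symmetrical diol the less polar bromo alcohol moves into toluene, away from the aqueous acid, so the second substitution is slow.

**Step 8**
Reactants: 13 8-bromooctan-1-ol
Product: 14 [(8-bromooctyl)oxy](tert-butyl)dimethylsilane
Conditions: TBSCl (1.1 equiv), imidazole (2 equiv), CH2Cl2, 0 °C → rt
Reagents that add atoms: tert-butyldimethylsilyl chloride `CC(C)(C)[Si](C)(C)Cl`
Why: Silylation of the primary alcohol gives an ether that withstands organolithium chemistry and comes off later together with the ring silyl ether.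

**Step 9**
Reactants: 14 [(8-bromooctyl)oxy](tert-butyl)dimethylsilane
Product: 15 tert-butyl[(8-iodooctyl)oxy]dimethylsilane
Conditions: NaI (3 equiv), acetone, reflux, 12 h
Reagents that add atoms: sodium iodide `[Na+].[I-]`
Why: The Finkelstein reaction (SN2 halide exchange) is driven by precipitation of NaBr, and the primary iodide is needed because it undergoes fast, clean lithium–iodine exchange where the bromide does not.

**Step 10 (fragment coupling)**
Reactants: 15 tert-butyl[(8-iodooctyl)oxy]dimethylsilane; 9 (4S,5R)-4-[(tert-butyldimethylsilyl)oxy]-5-[(Z)-pent-2-en-1-yl]cyclopent-2-en-1-one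
Product: 19 (1S,4S,5R)-4-[(tert-butyldimethylsilyl)oxy]-1-{8-[(tert-butyldimethylsilyl)oxy]octyl}-5-[(Z)-pent-2-en-1-yl]cyclopent-2-en-1-yl acetate, via silyloxyoctyllithium 16 (not isolated), via silyloxyoctylcerium dichloride 17 (not isolated), via dichlorocerium alkoxide 18 (not isolated)
Conditions: 15 (1.3 equiv), t-BuLi (2.6 equiv), Et2O–pentane, −78 °C; anhydrous CeCl3 (1.4 equiv), THF, −78 °C, 1 h; 9 (1.0 equiv), −78 °C, 1 h; Ac2O (5 equiv), DMAP (0.2 equiv), −78 °C → rt
Reagents that add atoms: acetic anhydride `CC(=O)OC(C)=O`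
Why: Lithium–iodine exchange and transmetalation give a weakly basic, oxophilic organocerium reagent (Imamoto conditions) whose 1,2-addition avoids enolisation and β-elimination of the silyloxy group, comes in anti to the adjacent C5 pentenyl group so that the C8 chain is trans and the oxygen cis to it (S-configured quaternary carbon), and alkoxide 18 is acetylated in the same flask.

**Step 11**
Reactants: 19 bis-silyl ether acetate
Product: 20 (1S,4S,5R)-4-hydroxy-1-(8-hydroxyoctyl)-5-[(Z)-pent-2-en-1-yl]cyclopent-2-en-1-yl acetate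
Conditions: HF·pyridine, pyridine–THF, 0 °C → rt
Reagents that add atoms: none
Why: Fluoride-mediated desilylation, driven by the strong Si–F bond, frees both alcohols under buffered conditions that leave the tertiary allylic acetate, both alkenes and all stereocentres untouched.

**Step 12**
Reactants: 20 diol acetate
Product: 21 8-{(1S,5S)-1-acetoxy-4-oxo-5-[(Z)-pent-2-en-1-yl]cyclopent-2-en-1-yl}octanoic acid (target)
Conditions: AZADO (5 mol %), PhI(OAc)2 (3.5 equiv), MeCN–pH 7 phosphate buffer (1:1), rt
Reagents that add atoms: water `O`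
Why: Nitroxyl/oxoammonium oxidation with the unhindered AZADO takes the secondary allylic alcohol to the enone and, with water present, the primary alcohol to the acid near neutral pH, so acetate is not eliminated and C5, already in the more stable arrangement with the two carbon chains trans, is not epimerised.

## Compound list
1 | (Z)-hex-3-en-1-ol | `CC/C=C\CCO` | starting material
2 | (Z)-hex-3-enal | `CC/C=C\CC=O` | intermediate
3 | furan | `c1ccoc1` | starting material
4 | 2-furyllithium | `[Li]c1ccco1` | intermediate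
5 | (±)-(Z)-1-(furan-2-yl)hex-3-en-1-ol (racemic carbinol) | `CC/C=C\CC(O)c1ccco1` | intermediate
6 | hydroxypentadienyl cation (O-protonated (7Z)-4-hydroxydeca-2,4,7-trienal) | `CC/C=C\CC=C(O)C=CC=[OH+]` | intermediate
7 | (±)-trans-4-hydroxy-5-[(Z)-pent-2-en-1-yl]cyclopent-2-en-1-one (racemate, both enantiomers written) | `CC/C=C\C[C@@H]1[C@@H](O)C=CC1=O.CC/C=C\C[C@H]1[C@H](O)C=CC1=O` | intermediate
8 | (4S,5R)-4-hydroxy-5-[(Z)-pent-2-en-1-yl]cyclopent-2-en-1-one | `CC/C=C\C[C@@H]1[C@@H](O)C=CC1=O` | intermediate
9 | (4S,5R)-4-[(tert-butyldimethylsilyl)oxy]-5-[(Z)-pent-2-en-1-yl]cyclopent-2-en-1-one | `CC/C=C\C[C@@H]1[C@@H](O[Si](C)(C)C(C)(C)C)C=CC1=O` | intermediate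
10 | (Z)-cyclooctene | `C1CC/C=C\CCC1` | starting material
11 | 8-hydroperoxy-8-methoxyoctanal | `COC(OO)CCCCCCC=O` | intermediate
12 | octane-1,8-diol | `OCCCCCCCCO` | intermediate
13 | 8-bromooctan-1-ol | `OCCCCCCCCBr` | intermediate
14 | [(8-bromooctyl)oxy](tert-butyl)dimethylsilane | `CC(C)(C)[Si](C)(C)OCCCCCCCCBr` | intermediate
15 | tert-butyl[(8-iodooctyl)oxy]dimethylsilane | `CC(C)(C)[Si](C)(C)OCCCCCCCCI` | intermediate
16 | {8-[(tert-butyldimethylsilyl)oxy]octyl}lithium | `[Li]CCCCCCCCO[Si](C)(C)C(C)(C)C` | intermediate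
17 | dichloro{8-[(tert-butyldimethylsilyl)oxy]octyl}cerium | `Cl[Ce](Cl)CCCCCCCCO[Si](C)(C)C(C)(C)C` | intermediate
18 | dichlorocerium (1S,4S,5R)-tertiary alkoxide from 17 and 9 | `CC/C=C\C[C@@H]1[C@@H](O[Si](C)(C)C(C)(C)C)C=C[C@]1(CCCCCCCCO[Si](C)(C)C(C)(C)C)O[Ce](Cl)Cl` | intermediate
19 | (1S,4S,5R)-4-[(tert-butyldimethylsilyl)oxy]-1-{8-[(tert-butyldimethylsilyl)oxy]octyl}-5-[(Z)-pent-2-en-1-yl]cyclopent-2-en-1-yl acetate | `CC/C=C\C[C@@H]1[C@@H](O[Si](C)(C)C(C)(C)C)C=C[C@]1(CCCCCCCCO[Si](C)(C)C(C)(C)C)OC(C)=O` | intermediate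
20 | (1S,4S,5R)-4-hydroxy-1-(8-hydroxyoctyl)-5-[(Z)-pent-2-en-1-yl]cyclopent-2-en-1-yl acetate | `CC/C=C\C[C@@H]1[C@@H](O)C=C[C@]1(CCCCCCCCO)OC(C)=O` | intermediate
21 | 8-{(1S,5S)-1-acetoxy-4-oxo-5-[(Z)-pent-2-en-1-yl]cyclopent-2-en-1-yl}octanoic acid | `CC/C=C\C[C@@H]1C(=O)C=C[C@]1(CCCCCCCC(=O)O)OC(C)=O` | target

## Counts and risks
Total step count: 12.
Longest linear sequence: 8 steps (1, 2, 3, 4, 5, 10, 11, 12). Steps 6–9 run in parallel.

**Step 3 (Piancatelli rearrangement).**
- Risk: the ionised carbinol can lose a proton from the neighbouring allylic CH2 and give a conjugated furyl diene or polymer. Product 7 can also drift to the 2-substituted isomer.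
- Fallback: the ring is closed by an aldol reaction instead of an electrocyclisation. It sets out from 1 and 2-furyllithium 4 and comes back at 7.
- Appel bromination of 1 (CBr4, PPh3, CH2Cl2, 0 °C) gives (Z)-1-bromohex-3-ene F1.
- F1 alkylates 4 (THF, −78 °C → rt) to give 2-[(Z)-hex-3-en-1-yl]furan F2.
- Sensitised photooxygenation (O2, tetraphenylporphyrin, hν, CH2Cl2, −78 °C) attacks the furan far faster than the disubstituted alkene. It gives 1-[(Z)-hex-3-en-1-yl]-2,3,7-trioxabicyclo[2.2.1]hept-5-ene F3.
- Me2S reduces F3 to (2Z,7Z)-4-oxodeca-2,7-dienal F4.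
- In pH 7.5 phosphate buffer–dioxane, C5 of F4 adds to the aldehyde in an intramolecular aldol reaction. Under equilibrating conditions this gives the trans-hydroxy enone 7.

**Step 4 (lipase resolution).**
- Risk: the selectivity factor and the sense of the enzyme are not secured for this substrate, and the yield cannot exceed half.
- Fallback: resolution is replaced by desymmetrisation. It sets out from 7 and comes back at 8.
- Dess–Martin oxidation of 7 gives the achiral 2-[(Z)-pent-2-en-1-yl]cyclopent-4-ene-1,3-dione F5, whose two carbonyl groups are enantiotopic.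
- A ketoreductase picked from a panel (NADPH recycled with glucose and glucose dehydrogenase, pH 7 buffer, 30 °C) reduces one of them to the (4S)-carbinol.
- The labile C5 then settles trans by enolisation. This gives 8 from all of the material instead of half.

**Step 10 (coupling and in situ acetylation).**
- Risk: each face of the carbonyl carries one substituent (pentenyl on one, OTBS on the other), so the diastereomer ratio may be modest. Loss of silanolate after enolisation and incomplete acetylation of the hindered cerium alkoxide are further risks.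
- Fallback: the order of events is changed and the ring silyl ether is dropped. It sets out from 8, with reagent 17 made from 15 as before, and comes back at 21.
- Free hydroxy enone 8 is treated with 2.5 equiv of 17 (THF, −78 °C). The first equivalent only deprotonates the OH, and the resulting small oxide cannot leave and barely shields its face.
- Aqueous work-up gives (1S,4S,5R)-1-{8-[(tert-butyldimethylsilyl)oxy]octyl}-5-[(Z)-pent-2-en-1-yl]cyclopent-2-ene-1,4-diol F6.
- MnO2 (CH2Cl2, rt) oxidises only the secondary allylic alcohol. This gives (4S,5S)-4-{8-[(tert-butyldimethylsilyl)oxy]octyl}-4-hydroxy-5-[(Z)-pent-2-en-1-yl]cyclopent-2-en-1-one F7.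
- Ac2O, DMAP and Et3N give (1S,5S)-1-{8-[(tert-butyldimethylsilyl)oxy]octyl}-4-oxo-5-[(Z)-pent-2-en-1-yl]cyclopent-2-en-1-yl acetate F8.
- HF·pyridine gives (1S,5S)-1-(8-hydroxyoctyl)-4-oxo-5-[(Z)-pent-2-en-1-yl]cyclopent-2-en-1-yl acetate F9.
- TEMPO/PhI(OAc)2 in MeCN–H2O takes the primary alcohol of F9 to the acid 21.

## Further compounds
F1 | step 3 | (Z)-1-bromohex-3-ene | `CC/C=C\CCBr`
F2 | step 3 | 2-[(Z)-hex-3-en-1-yl]furan | `CC/C=C\CCc1ccco1`
F3 | step 3 | 1-[(Z)-hex-3-en-1-yl]-2,3,7-trioxabicyclo[2.2.1]hept-5-ene | `CC/C=C\CCC12OOC(C=C1)O2`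
F4 | step 3 | (2Z,7Z)-4-oxodeca-2,7-dienal | `CC/C=C\CCC(=O)/C=C\C=O`
F5 | step 4 | 2-[(Z)-pent-2-en-1-yl]cyclopent-4-ene-1,3-dione | `CC/C=C\CC1C(=O)C=CC1=O`
F6 | step 10 | (1S,4S,5R)-1-{8-[(tert-butyldimethylsilyl)oxy]octyl}-5-[(Z)-pent-2-en-1-yl]cyclopent-2-ene-1,4-diol | `CC/C=C\C[C@@H]1[C@@H](O)C=C[C@]1(CCCCCCCCO[Si](C)(C)C(C)(C)C)O`
F7 | step 10 | (4S,5S)-4-{8-[(tert-butyldimethylsilyl)oxy]octyl}-4-hydroxy-5-[(Z)-pent-2-en-1-yl]cyclopent-2-en-1-one | `CC/C=C\C[C@@H]1C(=O)C=C[C@]1(CCCCCCCCO[Si](C)(C)C(C)(C)C)O`
F8 | step 10 | (1S,5S)-1-{8-[(tert-butyldimethylsilyl)oxy]octyl}-4-oxo-5-[(Z)-pent-2-en-1-yl]cyclopent-2-en-1-yl acetate | `CC/C=C\C[C@@H]1C(=O)C=C[C@]1(CCCCCCCCO[Si](C)(C)C(C)(C)C)OC(C)=O`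
F9 | step 10 | (1S,5S)-1-(8-hydroxyoctyl)-4-oxo-5-[(Z)-pent-2-en-1-yl]cyclopent-2-en-1-yl acetate | `CC/C=C\C[C@@H]1C(=O)C=C[C@]1(CCCCCCCCO)OC(C)=O`
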